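## Structural features

The target is a germacranolide: a ten-membered carbocycle (C1 to C10) fused at C6–C7 to a butenolide (lactone oxygen on C6, C7=C11, C12 carbonyl) that carries an acetoxymethyl group (C13) on C11. The carbocycle bears two trisubstituted epoxides, C1–C10 and C4–C5, each with a methyl group on its quaternary carbon and each cis on the ring, and a methacrylate ester on C8. There are six stereocentres (1R,4S,5R,6R,8R,10S). C4, C5 and C6 are contiguous, with the C5 epoxide oxygen and the C6 lactone oxygen on the same ring face. C8 faces C6 across the sp2 carbon C7 (syn-1,3 oxygens). The C1/C10 pair is insulated from the rest by C2–C3 and C9. The fragile groups are the epoxides (acid), the butenolide (its C6 hydrogen is acidic and sits next to the C4–C5 epoxide, so base can trigger β-elimination), the allylic acetate and the polymerisable methacrylate. The real difficulties are the ten-membered ring and the facial control of two epoxidations on it. Because both epoxides are cis, they derive from a (1(10)Z,4Z)-cyclodecadiene whose olefins flank C2–C3. The key step uses this: C2 and C3 are both allylic methylenes, and a sulfonyl group at C2 reverses its polarity so that it can alkylate an allylic bromide at C3.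

## Logic of the disconnections

38 ⇒ 37 ⇒ 36 ⇒ 35. The acyl C–O bonds at O8 (methacrylate) and O13 (acetate) are cut, and both hydroxyls are masked as silyl ethers. The methacrylate would not survive ozone or carbanions, and an acetate β to the lactone-forming carbanion would be eliminated. The gain is an endgame of one deprotection and two acylations. The demand is selective acetylation of the primary hydroxyl beside the hindered secondary one, without strong acid or base.

35 ⇒ 34 ⇒ 32 ⇒ 27 + 31. C7=C11 is cut as an intramolecular Horner–Wadsworth–Emmons olefination, the C7 carbonyl is traced to the C7 methylene, and the O6–C12 ester bond is cut. This brings C11–C13 in as one reagent and forms the tetrasubstituted olefin without a separate dehydration. The demand is a free C6 hydroxyl with O8 still protected, the methylene as the only alkene at the ozonolysis, and ring closure faster than enolisation of the ketone.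

27 ⇒ 26 ⇒ 25. Both epoxide C–O pairs are cut to the Z olefins (the O6 p-methoxybenzyl ether is restored first). Both epoxides have the same local sense, so one chiral ketone catalyst can set four stereocentres. The gain is a triene with only two stereocentres. The demand is reagent control of both faces on a ten-membered ring and preference for the trisubstituted olefins over the methylene.

25 ⇒ 24 ⇒ 22. The sulfonyl group is put back on C2 and the C2–C3 bond is cut. This is the only bond between two allylic carbons whose olefin geometry can be fixed in an open chain. The gain is an acyclic chain with two stereocentres. The demand is α-selective SN2 alkylation under high dilution, with no other acidic hydrogen in 22.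

22 ⇒ 21 ⇒ 20 ⇒ 18. C3–Br is traced to the C3 silyl ether and C2–S to the C2 allylic alcohol. The sulfone is installed first because sulfinate would otherwise attack both termini. The demand is selective cleavage of a primary silyl ether beside a secondary one and substitution without allylic transposition.

18 ⇒ 17 ⇒ 16 ⇒ 14 ⇒ 13. C2 is returned to the ester level, the C10–CH3 bond is cut as a syn cuprate addition to an ynoate, and C1–C2 as carboxylation of a terminal alkyne. This is the reliable way to a Z trisubstituted olefin with C9 and C2 cis. The demand is low temperature so the alkenylcuprate does not isomerise.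

13 ⇒ 12. C8–C9 is cut as a catalytic asymmetric propargylation. Making C8 the electrophile avoids a β,γ-unsaturated aldehyde and a basic allyl metal, and the catalyst sets C8 independently of C6. The demand is 1,2-addition to an α-substituted acrolein.

12 ⇒ 10 ⇒ 9 ⇒ 8 ⇒ 6. C7–C8 is cut as formylation of a vinyl metal, the vinyl metal is traced to a terminal alkyne by α-selective hydrostannation, and C6–C7 is cut as an enantioselective acetylide addition to a Z enal. An amine-catalysed acrylate addition to this enal was rejected: it offers no control of C6 and puts the Z geometry at risk. The demand is a catalyst-controlled addition and Markovnikov hydrometallation.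

6 ⇒ 4 ⇒ 3 ⇒ 1. C5–C6 is cut as formylation of a Z vinyllithium, and the C4–CH3 and C5–I bonds as anti carbomagnesiation–iodination of a propargylic alkoxide. The chelate fixes the Z geometry in one step from a three-carbon alcohol.

31 ⇒ 29 ⇒ 28. C11–C12 is cut as carboxylation of an α-lithiated phosphonate, after silylation of O13. The demand is trapping below the temperature of β-elimination.

## Other disconnections considered

Alternative 1: The cut is the O–C6 lactone bond. The ten-membered dienoic acid A2, whose C4 carbinol comes from (S)-linalool A3, is treated with I2/NaHCO3. The C12 carboxylate attacks C6 anti to the iodonium on the Z C5=C6 olefin and gives iodolactone A1. The C4 hydroxyl then displaces iodide with inversion to close the 4,5-epoxide.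
- In its favour: the C4–C5–C6 triad follows from a stereospecific anti addition and an SN2 closure, with C4 from the chiral pool. On this point it is better than the chosen plan, which relies on a reagent-controlled epoxidation of 25. The way from A1 to 38 (epoxide closure, desilylation, methacryloylation) is also shorter than the nine steps from 24.
- Against it: the step does not make the ten-membered ring, so A2 (with the 1,10-epoxide, C8 ether and a conjugated dienoic acid) must be reached by another macrocyclisation. The C5=C6 olefin is conjugated to the acid and poor toward iodine, and attack by the C4 hydroxyl can compete. The later base-mediated epoxide closure must be run beside an acidic C6 hydrogen and an allylic acetate.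
- Comparison: the chosen plan solves ring formation first on a robust skeleton and pays with the late epoxidation; this alternative does the reverse, and its step count depends on an unsolved route to A2.

Alternative 2: The cut is C8–C9. The potassium alkoxide of vinylcyclooctadienol A5 (KH, 18-crown-6) undergoes an oxyanion-accelerated [1,3] shift: C6–C9 breaks and C9 bonds to the vinyl terminus, giving cyclodecadienone A4.
- In its favour: both Z olefins are formed in an eight-membered ring, where Z is the only option, and the ring grows without high dilution or a group to remove. On ring construction it is equal to or better than the chosen plan.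
- Against it: A4 is achiral and carries only the C6 oxygen. The C8 oxygen, C11–C13 and all six stereocentres must be added to a flexible ring with no resident stereocentre. The C4=C5 olefin is conjugated to the C6 ketone and no longer behaves like C1=C10. The [3,3] pathway (C8 to C1) competes with the wanted [1,3] shift.
- Comparison: the chosen plan is longer before ring closure but brings C6 and C8 in with defined configuration; here the short ring synthesis is outweighed by a long, poorly controlled functionalisation.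

Alternative 3: The cut is C9–C10. SmI2 converts the bromoacetyl butenolide A7 into the samarium enolate of the C8 ketone, which adds to the C10 methyl ketone, chelated with the C1 p-methoxybenzyl ether, to give hydroxy ketone A6.
- In its favour: the ring is closed late with the butenolide, acetate and 4,5-epoxide in place, and the chelate sets C10. Samarium templating usually tolerates moderate dilution; on macrocyclisation efficiency it is equal to or better than the chosen step, and it needs no epoxidation of the C4=C5 olefin on the ring.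
- Against it: A7 contains an ene-dione-like butenolide, an allylic acetate and an epoxide next to the lactone carbinol, all reducible by divalent samarium. After ring closure the C8 ketone must still be reduced selectively and the C1/C10 diol turned into the epoxide with inversion at C1. The four stereocentres of A7 need their own asymmetric steps.
- Comparison: the chosen plan exposes only ethers, olefins and a sulfone to its ring-closing reagent, at the price of more steps after it.

Key step: step 16

Remark: the fixed precursor 22 and product 24 were checked against the target and are consistent in constitution, olefin geometry and configuration; no correction was needed. C6 changes descriptor (S in 7–25, 33 and 34; R in 26, 27, 32 and 35–38) only because the CIP ranking of C5 and C7 changes.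

Assumption: the facial sense of the Zn–ProPhenol alkynylation (step 4) and of the BINOL–Ti(OiPr)4 propargylation (step 8) is taken from the accepted models; the configurations of 8 and 13 are to be confirmed (Mosher esters) and the ligand antipode used if the sense is opposite.

## Route

Step 1
Reactants: 1 prop-2-yn-1-ol
Product: 3 (Z)-3-iodo-2-methylprop-2-en-1-ol, via alkenylmagnesium alkoxide 2 (not isolated)
Conditions: MeMgBr (3 equiv), CuI (10 mol %), Et2O–THF, −10 °C to rt; then I2, −78 °C to rt
Reagents that add atoms: methylmagnesium bromide C[Mg]Br; iodine II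
Why: Copper-catalysed anti carbomagnesiation of the magnesium alkoxide puts methyl on C2 and magnesium on C3 in a five-membered chelate, so iodinolysis gives iodine cis to the hydroxymethyl group; this fixes the C4=C5 geometry and the C15 methyl.

Step 2
Reactants: 3 (Z)-3-iodo-2-methylprop-2-en-1-ol
Product: 4 (Z)-tert-butyl[(3-iodo-2-methylprop-2-en-1-yl)oxy]dimethylsilane
Conditions: TBSCl, imidazole, CH2Cl2, 0 °C to rt
Reagents that add atoms: tert-butyldimethylsilyl chloride CC(C)(C)[Si](C)(C)Cl
Why: Standard silylation of a primary alcohol; this ether becomes the C3 oxygen and is the only primary silyl ether in the later intermediates.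

Step 3
Reactants: 4 (Z)-tert-butyl[(3-iodo-2-methylprop-2-en-1-yl)oxy]dimethylsilane
Product: 6 (Z)-4-(tert-butyldimethylsilyloxy)-3-methylbut-2-enal, via vinyllithium 5 (not isolated)
Conditions: t-BuLi (2.1 equiv), Et2O, −78 °C; then DMF, −78 to 0 °C
Reagents that add atoms: N,N-dimethylformamide CN(C)C=O
Why: Iodine–lithium exchange proceeds with retention of geometry and the vinyllithium is formylated by DMF; the Z enal is used at once to avoid isomerisation.

Step 4
Reactants: 6 (Z)-4-(tert-butyldimethylsilyloxy)-3-methylbut-2-enal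
Product: 8 (3S,4Z)-6-(tert-butyldimethylsilyloxy)-5-methylhex-4-en-1-yn-3-ol, via TMS-alkynol 7 (not isolated)
Conditions: Me3SiC≡CH, Me2Zn, (R,R)-ProPhenol (10 mol %), Ph3P=O (20 mol %), toluene, 4 °C; then K2CO3, MeOH, rt
Reagents that add atoms: ethynyltrimethylsilane C#C[Si](C)(C)C
Why: Zn–ProPhenol alkynylation: the dinuclear zinc catalyst delivers the zinc acetylide to one face of the enal, a favourable substrate class, with no amine present to isomerise the Z olefin. C6 is set here (S, alkynyl ranking above alkenyl); K2CO3/MeOH then cleaves the C–Si bond of 7.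

Step 5
Reactants: 8 (3S,4Z)-6-(tert-butyldimethylsilyloxy)-5-methylhex-4-en-1-yn-3-ol
Product: 9 (3S,4Z)-6-(tert-butyldimethylsilyloxy)-3-(4-methoxybenzyloxy)-5-methylhex-4-en-1-yne
Conditions: NaH (1.1 equiv), PMBCl, Bu4NI (cat.), THF–DMF, 0 °C
Reagents that add atoms: 4-methoxybenzyl chloride COc1ccc(CCl)cc1
Why: Williamson etherification of the alkoxide; basic conditions avoid ionisation of the doubly activated carbinol, and one equivalent of base at 0 °C leaves the alkyne C–H and the C6 hydrogen alone.

Step 6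
Reactants: 9 (3S,4Z)-6-(tert-butyldimethylsilyloxy)-3-(4-methoxybenzyloxy)-5-methylhex-4-en-1-yne
Product: 10 (3S,4Z)-6-(tert-butyldimethylsilyloxy)-3-(4-methoxybenzyloxy)-5-methyl-2-(tributylstannyl)hexa-1,4-diene
Conditions: Bu3SnH, Mo(CO)3(CNt-Bu)3 (3 mol %), hydroquinone (cat.), THF, 55 °C
Reagents that add atoms: tributyltin hydride CCCC[SnH](CCCC)CCCC
Why: Molybdenum-catalysed hydrostannation of propargylic ethers is α-selective (tin on the carbon next to the oxygenated centre), giving the 1,1-disubstituted vinylstannane; alkenes and both ethers are inert.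

Step 7
Reactants: 10 (3S,4Z)-6-(tert-butyldimethylsilyloxy)-3-(4-methoxybenzyloxy)-5-methyl-2-(tributylstannyl)hexa-1,4-diene
Product: 12 (3S,4Z)-6-(tert-butyldimethylsilyloxy)-3-(4-methoxybenzyloxy)-5-methyl-2-methylidenehex-4-enal, via vinyllithium 11 (not isolated)
Conditions: n-BuLi, THF, −78 °C; then DMF, −78 to 0 °C
Reagents that add atoms: N,N-dimethylformamide CN(C)C=O
Why: Tin–lithium exchange gives the α-substituted vinyllithium, which DMF traps as the 2-substituted acrolein (C8 aldehyde); exchange at −78 °C is faster than deprotonation at C6 or loss of the alkoxide.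

Step 8
Reactants: 12 (3S,4Z)-6-(tert-butyldimethylsilyloxy)-3-(4-methoxybenzyloxy)-5-methyl-2-methylidenehex-4-enal
Product: 13 (4R,6S,7Z)-9-(tert-butyldimethylsilyloxy)-6-(4-methoxybenzyloxy)-8-methyl-5-methylidenenon-7-en-1-yn-4-ol
Conditions: (R)-BINOL (20 mol %), Ti(OiPr)4 (10 mol %), 4 Å MS, allenylSnBu3, CH2Cl2, −20 °C
Reagents that add atoms: tributyl(propa-1,2-dien-1-yl)stannane C=C=C[Sn](CCCC)(CCCC)CCCC
Why: Keck-type asymmetric propargylation: the BINOL–titanium Lewis acid activates the aldehyde and the allenylstannane adds in an SE2′ sense to give the homopropargylic alcohol. (R)-BINOL gives the R carbinol when the aldehyde substituent outranks the new CH2, so C8 is set by the catalyst and not by the remote C6 centre.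

Step 9
Reactants: 13 (4R,6S,7Z)-9-(tert-butyldimethylsilyloxy)-6-(4-methoxybenzyloxy)-8-methyl-5-methylidenenon-7-en-1-yn-4-ol
Product: 14 (4R,6S,7Z)-4,9-bis(tert-butyldimethylsilyloxy)-6-(4-methoxybenzyloxy)-8-methyl-5-methylidenenon-7-en-1-yne
Conditions: TBSOTf, 2,6-lutidine, CH2Cl2, −78 °C
Reagents that add atoms: tert-butyldimethylsilyl triflate CC(C)(C)[Si](C)(C)OS(=O)(=O)C(F)(F)F
Why: Silylation of the secondary allylic alcohol with the triflate and a hindered base; this is the O8 protecting group that stays until step 25.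

Step 10
Reactants: 14 (4R,6S,7Z)-4,9-bis(tert-butyldimethylsilyloxy)-6-(4-methoxybenzyloxy)-8-methyl-5-methylidenenon-7-en-1-yne
Product: 16 methyl (5R,7S,8Z)-5,10-bis(tert-butyldimethylsilyloxy)-7-(4-methoxybenzyloxy)-9-methyl-6-methylidenedec-8-en-2-ynoate, via lithium acetylide 15 (not isolated)
Conditions: n-BuLi (1.05 equiv), THF, −78 °C; then ClCO2Me, −78 to 0 °C
Reagents that add atoms: methyl chloroformate COC(=O)Cl
Why: The terminal alkyne C–H is the most acidic site, and the acetylide is C-acylated by the chloroformate; this adds C2 at the ester level.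

Step 11
Reactants: 16 methyl (5R,7S,8Z)-5,10-bis(tert-butyldimethylsilyloxy)-7-(4-methoxybenzyloxy)-9-methyl-6-methylidenedec-8-en-2-ynoate
Product: 17 methyl (2Z,5R,7S,8Z)-5,10-bis(tert-butyldimethylsilyloxy)-7-(4-methoxybenzyloxy)-3,9-dimethyl-6-methylidenedeca-2,8-dienoate
Conditions: Me2CuLi, THF, −78 °C; sat. aq. NH4Cl at −78 °C
Reagents that add atoms: lithium dimethylcuprate [Li+].C[Cu-]C
Why: Syn conjugate addition of the cuprate and protonation of the alkenylcuprate at −78 °C give the Z enoate (ester cis to C9); this fixes the C1=C10 geometry and the C14 methyl.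

Step 12
Reactants: 17 methyl (2Z,5R,7S,8Z)-5,10-bis(tert-butyldimethylsilyloxy)-7-(4-methoxybenzyloxy)-3,9-dimethyl-6-methylidenedeca-2,8-dienoate
Product: 18 (2Z,5R,7S,8Z)-5,10-bis(tert-butyldimethylsilyloxy)-7-(4-methoxybenzyloxy)-3,9-dimethyl-6-methylidenedeca-2,8-dien-1-ol
Conditions: i-Bu2AlH (2.5 equiv), CH2Cl2, −78 °C; aq. KNa tartrate
Reagents that add atoms: none
Why: 1,2-Reduction of the enoate to the allylic alcohol; the olefin geometry and the ethers are untouched.

Step 13
Reactants: 18 (2Z,5R,7S,8Z)-5,10-bis(tert-butyldimethylsilyloxy)-7-(4-methoxybenzyloxy)-3,9-dimethyl-6-methylidenedeca-2,8-dien-1-ol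
Product: 20 [(2Z,5R,7S,8Z)-5,10-bis(tert-butyldimethylsilyloxy)-7-(4-methoxybenzyloxy)-3,9-dimethyl-6-methylidenedeca-2,8-dien-1-yl] phenyl sulfone, via allylic mesylate 19 (not isolated)
Conditions: MsCl, Et3N, CH2Cl2, −40 °C; then PhSO2Na, Bu4NI (cat.), DMF, rt
Reagents that add atoms: sodium benzenesulfinate [Na+].[O-]S(=O)c1ccccc1; methanesulfonyl chloride CS(=O)(=O)Cl (retained only in 19)
Why: Mesylation, then SN2 displacement by sulfinate sulfur at the primary allylic carbon; the γ carbon is fully substituted, so SN2′ is not competitive and the Z geometry is kept.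

Step 14
Reactants: 20 [(2Z,5R,7S,8Z)-5,10-bis(tert-butyldimethylsilyloxy)-7-(4-methoxybenzyloxy)-3,9-dimethyl-6-methylidenedeca-2,8-dien-1-yl] phenyl sulfone
Product: 21 (2Z,4S,6R,8Z)-6-(tert-butyldimethylsilyloxy)-4-(4-methoxybenzyloxy)-2,8-dimethyl-5-methylidene-10-(phenylsulfonyl)deca-2,8-dien-1-ol
Conditions: HF·pyridine, pyridine, THF, 0 °C
Reagents that add atoms: none
Why: Buffered HF·pyridine cleaves the unhindered primary allylic silyl ether much faster than the secondary one next to the methylene; the benzyl ether and sulfone are stable.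

Step 15
Reactants: 21 (2Z,4S,6R,8Z)-6-(tert-butyldimethylsilyloxy)-4-(4-methoxybenzyloxy)-2,8-dimethyl-5-methylidene-10-(phenylsulfonyl)deca-2,8-dien-1-ol
Product: 22 [(2Z,5R,7S,8Z)-10-bromo-5-(tert-butyldimethylsilyloxy)-7-(4-methoxybenzyloxy)-3,9-dimethyl-6-methylidenedeca-2,8-dien-1-yl] phenyl sulfone
Conditions: CBr4, PPh3, 2,6-lutidine (cat.), CH2Cl2, −20 to 0 °C
Reagents that add atoms: carbon tetrabromide BrC(Br)(Br)Br
Why: Appel bromination under neutral conditions; SN2 at the primary carbon keeps the Z olefin and does not disturb the acidic sulfone. 22 is used directly.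

Step 16
Reactants: 22 [(2Z,5R,7S,8Z)-10-bromo-5-(tert-butyldimethylsilyloxy)-7-(4-methoxybenzyloxy)-3,9-dimethyl-6-methylidenedeca-2,8-dien-1-yl] phenyl sulfone
Product: 24 (1(10)Z,4Z,6S,8R)-8-(tert-butyldimethylsilyloxy)-6-(4-methoxybenzyloxy)-4,10-dimethyl-7-methylidene-2-(phenylsulfonyl)cyclodeca-1(10),4-diene (ring numbered as in the target; both C2 epimers), via sodium sulfonyl carbanion 23 (not isolated)
Conditions: NaN(SiMe3)2 (1.3 equiv), THF, 0 °C; 22 added by syringe pump over 10 h (final 2 mM)
Reagents that add atoms: none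
Why: The base removes the C2 hydrogen (α to sulfonyl and allylic, by far the most acidic in 22), and the carbanion displaces bromide from the primary allylic C3 in an SN2 process. The closest known reaction type is the intramolecular alkylation of allylic sulfone carbanions by allylic halides, used for medium and large carbocycles before reductive removal of the sulfonyl group. The ring is closed in a 10-exo-tet mode. No lasting stereocentre is made: C2 forms as both epimers and becomes a methylene in step 17, and C6 and C8 carry no acidic hydrogen. The step needs α- and not γ-alkylation of the ambident anion; γ attack at the fully substituted C10 would also require an eight-membered ring. It needs SN2 and not SN2′ attack, which is favoured because C5 is substituted and next to the C6 ether. It needs cyclisation and not oligomerisation: slow addition keeps the anion dilute, and the two Z olefins fold the chain so that C2 and C3 approach. Neither allylic terminus ionises, so both geometries are conserved.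

Step 17
Reactants: 24 (1(10)Z,4Z,6S,8R)-8-(tert-butyldimethylsilyloxy)-6-(4-methoxybenzyloxy)-4,10-dimethyl-7-methylidene-2-(phenylsulfonyl)cyclodeca-1(10),4-diene
Product: 25 (1(10)Z,4Z,6S,8R)-8-(tert-butyldimethylsilyloxy)-6-(4-methoxybenzyloxy)-4,10-dimethyl-7-methylidenecyclodeca-1(10),4-diene
Conditions: PdCl2(dppp) (5 mol %), LiBHEt3, THF, 0 °C
Reagents that add atoms: none
Why: Palladium-catalysed hydride substitution of an allylic sulfone: ionisation to the π-allyl complex and hydride delivery to the less substituted terminus C2 keep the C1=C10 position. Hydride transfer is fast relative to π–σ–π isomerisation, so the Z geometry should be kept; both C2 epimers converge on 25.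

Step 18
Reactants: 25 (1(10)Z,4Z,6S,8R)-8-(tert-butyldimethylsilyloxy)-6-(4-methoxybenzyloxy)-4,10-dimethyl-7-methylidenecyclodeca-1(10),4-diene
Product: 26 (1R,4S,5R,6R,8R,10S)-8-(tert-butyldimethylsilyloxy)-1,10:4,5-diepoxy-6-(4-methoxybenzyloxy)-4,10-dimethyl-7-methylidenecyclodecane
Conditions: D-fructose-derived Shi ketone (0.6 equiv), KHSO5 (as Oxone, 2KHSO5·KHSO4·K2SO4), K2CO3, Bu4NHSO4, MeCN–CH2(OMe)2–aq. Na2B4O7/Na2EDTA, 0 °C
Reagents that add atoms: potassium peroxymonosulfate [K+].[O-]S(=O)(=O)OO
Why: Shi epoxidation: the chiral dioxirane reacts through a spiro transition state and, for trisubstituted olefins, gives the epoxide that is R at the CH carbon (the sense of its (R,R) epoxide of 1-phenylcyclohexene, which has the same ring/exocyclic pattern as both olefins of 25). This corresponds to 1R,10S and 4S,5R. The two electron-rich trisubstituted olefins should react before the 1,1-disubstituted methylene, which is deactivated by two allylic oxygens.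

Step 19
Reactants: 26 (1R,4S,5R,6R,8R,10S)-8-(tert-butyldimethylsilyloxy)-1,10:4,5-diepoxy-6-(4-methoxybenzyloxy)-4,10-dimethyl-7-methylidenecyclodecane
Product: 27 (1R,4S,5R,6R,8R,10S)-8-(tert-butyldimethylsilyloxy)-1,10:4,5-diepoxy-4,10-dimethyl-7-methylidenecyclodecan-6-ol
Conditions: DDQ, CH2Cl2–pH 7 phosphate buffer, 0 °C
Reagents that add atoms: none
Why: Oxidative cleavage of the p-methoxybenzyl ether under buffered neutral conditions, which epoxides and the silyl ether tolerate; removing the arene here also protects it from ozone in step 23.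

Step 20
Reactants: 28 diethyl (2-hydroxyethyl)phosphonate
Product: 29 diethyl [2-(tert-butyldimethylsilyloxy)ethyl]phosphonate
Conditions: TBSCl, imidazole, CH2Cl2, rt
Reagents that add atoms: tert-butyldimethylsilyl chloride CC(C)(C)[Si](C)(C)Cl
Why: Standard silylation; this oxygen becomes O13.

Step 21
Reactants: 29 diethyl [2-(tert-butyldimethylsilyloxy)ethyl]phosphonate
Product: 31 3-(tert-butyldimethylsilyloxy)-2-(diethoxyphosphoryl)propanoic acid (racemic), via lithiated phosphonate 30 (not isolated)
Conditions: LiN(i-Pr)2 (2.1 equiv), THF, −78 °C; then CO2, −78 °C; cold 1 M HCl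
Reagents that add atoms: carbon dioxide O=C=O
Why: α-Lithiation of an alkylphosphonate and carboxylation is a known route to phosphonoacetic acids; at −78 °C trapping should outrun β-elimination of the silyloxide, and the second equivalent of base covers the more acidic product.

Step 22
Reactants: 27 (1R,4S,5R,6R,8R,10S)-8-(tert-butyldimethylsilyloxy)-1,10:4,5-diepoxy-4,10-dimethyl-7-methylidenecyclodecan-6-ol; 31 3-(tert-butyldimethylsilyloxy)-2-(diethoxyphosphoryl)propanoic acid
Product: 32 C6 ester of 27 with 31 (both epimers at the phosphonate carbon)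
Conditions: DCC, DMAP (cat.), CH2Cl2, 0 °C to rt
Reagents that add atoms: none
Why: Steglich esterification; phosphonoacetic acids acylate hindered secondary alcohols well under carbodiimide activation, and the neutral conditions spare the epoxy alcohol.

Step 23
Reactants: 32 C6 ester of 27 with 31
Product: 34 C7 ketone: (1R,4S,5R,6S,8R,10S)-8-(tert-butyldimethylsilyloxy)-1,10:4,5-diepoxy-4,10-dimethyl-7-oxocyclodecan-6-yl 3-(tert-butyldimethylsilyloxy)-2-(diethoxyphosphoryl)propanoate, via spiro ozonide 33 (not isolated)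
Conditions: O3, CH2Cl2, −78 °C; then Me2S, −78 °C to rt
Reagents that add atoms: ozone [O-][O+]=O
Why: Ozonolysis of the only remaining C=C with reductive work-up; epoxides, silyl ethers and the phosphonate ester are inert to ozone.

Step 24
Reactants: 34 C7 ketone
Product: 35 (1R,4S,5R,6R,8R,10S)-8,13-bis(tert-butyldimethylsilyloxy)-1,10:4,5-diepoxygermacr-7(11)-en-12,6-olide
Conditions: LiCl, i-Pr2NEt, MeCN, 0 °C to rt
Reagents that add atoms: none
Why: Intramolecular Horner–Wadsworth–Emmons olefination under Masamune–Roush conditions: the lithium-chelated phosphonate is the most acidic site, and its carbanion adds to the adjacent ketone through a five-membered transition state. Loss of diethyl phosphate forms C7=C11 and the butenolide; the mild amine base limits enolisation at C6 and C8.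

Step 25
Reactants: 35 (1R,4S,5R,6R,8R,10S)-8,13-bis(tert-butyldimethylsilyloxy)-1,10:4,5-diepoxygermacr-7(11)-en-12,6-olide
Product: 36 (1R,4S,5R,6R,8R,10S)-1,10:4,5-diepoxy-8,13-dihydroxygermacr-7(11)-en-12,6-olide
Conditions: HF·pyridine, pyridine, THF, 0 °C to rt
Reagents that add atoms: none
Why: Buffered HF·pyridine removes both silyl ethers; these conditions are known to spare trisubstituted epoxides and avoid the basicity of fluoride salts toward the C6 hydrogen.

Step 26
Reactants: 36 (1R,4S,5R,6R,8R,10S)-1,10:4,5-diepoxy-8,13-dihydroxygermacr-7(11)-en-12,6-olide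
Product: 37 (1R,4S,5R,6R,8R,10S)-13-acetoxy-1,10:4,5-diepoxy-8-hydroxygermacr-7(11)-en-12,6-olide
Conditions: AcCl (1.1 equiv), 2,4,6-collidine, CH2Cl2, −78 °C
Reagents that add atoms: acetyl chloride CC(=O)Cl
Why: Acetyl chloride with a hindered pyridine base at low temperature acylates primary alcohols selectively; the C8 hydroxyl is secondary and flanked by the butenolide and the ring.

Step 27
Reactants: 37 (1R,4S,5R,6R,8R,10S)-13-acetoxy-1,10:4,5-diepoxy-8-hydroxygermacr-7(11)-en-12,6-olide
Product: 38 (1R,4S,5R,6R,8R,10S)-13-acetoxy-1,10:4,5-diepoxy-8-(methacryloyloxy)germacr-7(11)-en-12,6-olide (target)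
Conditions: methacrylic anhydride, Et3N, DMAP (cat.), CH2Cl2, 0 °C
Reagents that add atoms: methacrylic anhydride C=C(C)C(=O)OC(=O)C(C)=C
Why: DMAP-catalysed acylation of the secondary alcohol with retention at C8; short reaction time and a weak amine base protect the C6 hydrogen and the epoxides.

## Compound list

1 | prop-2-yn-1-ol | C#CCO | starting material
2 | bromomagnesium (Z)-3-(bromomagnesio)-2-methylprop-2-en-1-olate | Br[Mg]/C=C(C)\CO[Mg]Br | intermediate
3 | (Z)-3-iodo-2-methylprop-2-en-1-ol | I/C=C(C)\CO | intermediate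
4 | (Z)-tert-butyl[(3-iodo-2-methylprop-2-en-1-yl)oxy]dimethylsilane | I/C=C(C)\CO[Si](C)(C)C(C)(C)C | intermediate
5 | (Z)-[3-(tert-butyldimethylsilyloxy)-2-methylprop-1-en-1-yl]lithium | [Li]/C=C(C)\CO[Si](C)(C)C(C)(C)C | intermediate
6 | (Z)-4-(tert-butyldimethylsilyloxy)-3-methylbut-2-enal | O=C/C=C(C)\CO[Si](C)(C)C(C)(C)C | intermediate
7 | (3S,4Z)-6-(tert-butyldimethylsilyloxy)-5-methyl-1-(trimethylsilyl)hex-4-en-1-yn-3-ol | C[Si](C)(C)C#C[C@@H](O)/C=C(C)\CO[Si](C)(C)C(C)(C)C | intermediate
8 | (3S,4Z)-6-(tert-butyldimethylsilyloxy)-5-methylhex-4-en-1-yn-3-ol | C#C[C@@H](O)/C=C(C)\CO[Si](C)(C)C(C)(C)C | intermediate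
9 | (3S,4Z)-6-(tert-butyldimethylsilyloxy)-3-(4-methoxybenzyloxy)-5-methylhex-4-en-1-yne | C#C[C@@H](OCc1ccc(OC)cc1)/C=C(C)\CO[Si](C)(C)C(C)(C)C | intermediate
10 | (3S,4Z)-6-(tert-butyldimethylsilyloxy)-3-(4-methoxybenzyloxy)-5-methyl-2-(tributylstannyl)hexa-1,4-diene | C=C([Sn](CCCC)(CCCC)CCCC)[C@@H](OCc1ccc(OC)cc1)/C=C(C)\CO[Si](C)(C)C(C)(C)C | intermediate
11 | (3S,4Z)-[6-(tert-butyldimethylsilyloxy)-3-(4-methoxybenzyloxy)-5-methylhexa-1,4-dien-2-yl]lithium | C=C([Li])[C@@H](OCc1ccc(OC)cc1)/C=C(C)\CO[Si](C)(C)C(C)(C)C | intermediate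
12 | (3S,4Z)-6-(tert-butyldimethylsilyloxy)-3-(4-methoxybenzyloxy)-5-methyl-2-methylidenehex-4-enal | C=C(C=O)[C@@H](OCc1ccc(OC)cc1)/C=C(C)\CO[Si](C)(C)C(C)(C)C | intermediate
13 | (4R,6S,7Z)-9-(tert-butyldimethylsilyloxy)-6-(4-methoxybenzyloxy)-8-methyl-5-methylidenenon-7-en-1-yn-4-ol | C#CC[C@@H](O)C(=C)[C@@H](OCc1ccc(OC)cc1)/C=C(C)\CO[Si](C)(C)C(C)(C)C | intermediate
14 | (4R,6S,7Z)-4,9-bis(tert-butyldimethylsilyloxy)-6-(4-methoxybenzyloxy)-8-methyl-5-methylidenenon-7-en-1-yne | C#CC[C@@H](O[Si](C)(C)C(C)(C)C)C(=C)[C@@H](OCc1ccc(OC)cc1)/C=C(C)\CO[Si](C)(C)C(C)(C)C | intermediate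
15 | lithium acetylide of 14 | [Li]C#CC[C@@H](O[Si](C)(C)C(C)(C)C)C(=C)[C@@H](OCc1ccc(OC)cc1)/C=C(C)\CO[Si](C)(C)C(C)(C)C | intermediate
16 | methyl (5R,7S,8Z)-5,10-bis(tert-butyldimethylsilyloxy)-7-(4-methoxybenzyloxy)-9-methyl-6-methylidenedec-8-en-2-ynoate | COC(=O)C#CC[C@@H](O[Si](C)(C)C(C)(C)C)C(=C)[C@@H](OCc1ccc(OC)cc1)/C=C(C)\CO[Si](C)(C)C(C)(C)C | intermediate
17 | methyl (2Z,5R,7S,8Z)-5,10-bis(tert-butyldimethylsilyloxy)-7-(4-methoxybenzyloxy)-3,9-dimethyl-6-methylidenedeca-2,8-dienoate | COC(=O)/C=C(C)\C[C@@H](O[Si](C)(C)C(C)(C)C)C(=C)[C@@H](OCc1ccc(OC)cc1)/C=C(C)\CO[Si](C)(C)C(C)(C)C | intermediate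
18 | (2Z,5R,7S,8Z)-5,10-bis(tert-butyldimethylsilyloxy)-7-(4-methoxybenzyloxy)-3,9-dimethyl-6-methylidenedeca-2,8-dien-1-ol | OC/C=C(C)\C[C@@H](O[Si](C)(C)C(C)(C)C)C(=C)[C@@H](OCc1ccc(OC)cc1)/C=C(C)\CO[Si](C)(C)C(C)(C)C | intermediate
19 | methanesulfonate of 18 | CS(=O)(=O)OC/C=C(C)\C[C@@H](O[Si](C)(C)C(C)(C)C)C(=C)[C@@H](OCc1ccc(OC)cc1)/C=C(C)\CO[Si](C)(C)C(C)(C)C | intermediate
20 | [(2Z,5R,7S,8Z)-5,10-bis(tert-butyldimethylsilyloxy)-7-(4-methoxybenzyloxy)-3,9-dimethyl-6-methylidenedeca-2,8-dien-1-yl] phenyl sulfone | O=S(=O)(C/C=C(C)\C[C@@H](O[Si](C)(C)C(C)(C)C)C(=C)[C@@H](OCc1ccc(OC)cc1)/C=C(C)\CO[Si](C)(C)C(C)(C)C)c1ccccc1 | intermediate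
21 | (2Z,4S,6R,8Z)-6-(tert-butyldimethylsilyloxy)-4-(4-methoxybenzyloxy)-2,8-dimethyl-5-methylidene-10-(phenylsulfonyl)deca-2,8-dien-1-ol | O=S(=O)(C/C=C(C)\C[C@@H](O[Si](C)(C)C(C)(C)C)C(=C)[C@@H](OCc1ccc(OC)cc1)/C=C(C)\CO)c1ccccc1 | intermediate
22 | [(2Z,5R,7S,8Z)-10-bromo-5-(tert-butyldimethylsilyloxy)-7-(4-methoxybenzyloxy)-3,9-dimethyl-6-methylidenedeca-2,8-dien-1-yl] phenyl sulfone (C2 sulfone, C3 bromide) | O=S(=O)(C/C=C(C)\C[C@@H](O[Si](C)(C)C(C)(C)C)C(=C)[C@@H](OCc1ccc(OC)cc1)/C=C(C)\CBr)c1ccccc1 | intermediate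
23 | sodium α-sulfonyl carbanion of 22 | [Na+].O=S(=O)([CH-]/C=C(C)\C[C@@H](O[Si](C)(C)C(C)(C)C)C(=C)[C@@H](OCc1ccc(OC)cc1)/C=C(C)\CBr)c1ccccc1 | intermediate
24 | (1(10)Z,4Z,6S,8R)-8-(tert-butyldimethylsilyloxy)-6-(4-methoxybenzyloxy)-4,10-dimethyl-7-methylidene-2-(phenylsulfonyl)cyclodeca-1(10),4-diene, both C2 epimers | CC(C)(C)[Si](C)(C)O[C@@H]1C/C(C)=C\C(S(=O)(=O)c2ccccc2)C/C(C)=C\[C@H](OCc2ccc(OC)cc2)C1=C | intermediate
25 | (1(10)Z,4Z,6S,8R)-8-(tert-butyldimethylsilyloxy)-6-(4-methoxybenzyloxy)-4,10-dimethyl-7-methylidenecyclodeca-1(10),4-diene | CC(C)(C)[Si](C)(C)O[C@@H]1C/C(C)=C\CC/C(C)=C\[C@H](OCc2ccc(OC)cc2)C1=C | intermediate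
26 | (1R,4S,5R,6R,8R,10S)-8-(tert-butyldimethylsilyloxy)-1,10:4,5-diepoxy-6-(4-methoxybenzyloxy)-4,10-dimethyl-7-methylidenecyclodecane | CC(C)(C)[Si](C)(C)O[C@@H]1C[C@]2(C)O[C@@H]2CC[C@]2(C)O[C@@H]2[C@H](OCc2ccc(OC)cc2)C1=C | intermediate
27 | (1R,4S,5R,6R,8R,10S)-8-(tert-butyldimethylsilyloxy)-1,10:4,5-diepoxy-4,10-dimethyl-7-methylidenecyclodecan-6-ol | CC(C)(C)[Si](C)(C)O[C@@H]1C[C@]2(C)O[C@@H]2CC[C@]2(C)O[C@@H]2[C@H](O)C1=C | intermediate
28 | diethyl (2-hydroxyethyl)phosphonate | CCOP(=O)(CCO)OCC | starting material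
29 | diethyl [2-(tert-butyldimethylsilyloxy)ethyl]phosphonate | CCOP(=O)(CCO[Si](C)(C)C(C)(C)C)OCC | intermediate
30 | α-lithiated 29 | CCOP(=O)(OCC)C([Li])CO[Si](C)(C)C(C)(C)C | intermediate
31 | 3-(tert-butyldimethylsilyloxy)-2-(diethoxyphosphoryl)propanoic acid (racemic) | CCOP(=O)(OCC)C(CO[Si](C)(C)C(C)(C)C)C(=O)O | intermediate
32 | (1R,4S,5R,6R,8R,10S)-8-(tert-butyldimethylsilyloxy)-1,10:4,5-diepoxy-4,10-dimethyl-7-methylidenecyclodecan-6-yl 3-(tert-butyldimethylsilyloxy)-2-(diethoxyphosphoryl)propanoate | CC(C)(C)[Si](C)(C)O[C@@H]1C[C@]2(C)O[C@@H]2CC[C@]2(C)O[C@@H]2[C@H](OC(=O)C(CO[Si](C)(C)C(C)(C)C)P(=O)(OCC)OCC)C1=C | intermediate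
33 | spiro 1,2,4-trioxolane (ozonide) of 32 at C7 | CC(C)(C)[Si](C)(C)O[C@@H]1C[C@]2(C)O[C@@H]2CC[C@]2(C)O[C@@H]2[C@H](OC(=O)C(CO[Si](C)(C)C(C)(C)C)P(=O)(OCC)OCC)C13OCOO3 | intermediate
34 | (1R,4S,5R,6S,8R,10S)-8-(tert-butyldimethylsilyloxy)-1,10:4,5-diepoxy-4,10-dimethyl-7-oxocyclodecan-6-yl 3-(tert-butyldimethylsilyloxy)-2-(diethoxyphosphoryl)propanoate | CC(C)(C)[Si](C)(C)O[C@@H]1C[C@]2(C)O[C@@H]2CC[C@]2(C)O[C@@H]2[C@H](OC(=O)C(CO[Si](C)(C)C(C)(C)C)P(=O)(OCC)OCC)C1=O | intermediate
35 | (1R,4S,5R,6R,8R,10S)-8,13-bis(tert-butyldimethylsilyloxy)-1,10:4,5-diepoxygermacr-7(11)-en-12,6-olide | CC(C)(C)[Si](C)(C)O[C@@H]1C[C@]2(C)O[C@@H]2CC[C@]2(C)O[C@@H]2[C@@H]2OC(=O)C(CO[Si](C)(C)C(C)(C)C)=C21 | intermediate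
36 | (1R,4S,5R,6R,8R,10S)-1,10:4,5-diepoxy-8,13-dihydroxygermacr-7(11)-en-12,6-olide | O[C@@H]1C[C@]2(C)O[C@@H]2CC[C@]2(C)O[C@@H]2[C@@H]2OC(=O)C(CO)=C21 | intermediate
37 | (1R,4S,5R,6R,8R,10S)-13-acetoxy-1,10:4,5-diepoxy-8-hydroxygermacr-7(11)-en-12,6-olide | O[C@@H]1C[C@]2(C)O[C@@H]2CC[C@]2(C)O[C@@H]2[C@@H]2OC(=O)C(COC(C)=O)=C21 | intermediate
38 | (1R,4S,5R,6R,8R,10S)-13-acetoxy-1,10:4,5-diepoxy-8-(methacryloyloxy)germacr-7(11)-en-12,6-olide (CNP0212980.1) | C=C(C)C(=O)O[C@@H]1C[C@]2(C)O[C@@H]2CC[C@]2(C)O[C@@H]2[C@@H]2OC(=O)C(COC(C)=O)=C21 | target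

## Step count and least certain steps

Total: 27 steps. Longest linear sequence: 25 steps (steps 1–19 and 22–27); steps 20–21 are the side branch to 31.

Step 16 (key step). What may go wrong: intermolecular alkylation outcompeting ring closure because of transannular strain in the ten-membered transition state, γ-alkylation of the allyl anion, or base-induced loss of HBr. Fallback (sets out from 18, comes back at 25): the roles of the two termini are exchanged so that the nucleophile sits at C3 and the bromide on the less hindered C2. Acetylation of 18 (Ac2O, pyridine) gives the C2 acetate F1. Selective cleavage of the primary silyl ether (HF·pyridine) gives the C3 alcohol F2. Mesylation and PhSO2Na give the C3 phenyl sulfone F3. Methanolysis (K2CO3, MeOH) frees the C2 alcohol F4. CBr4/PPh3 gives the C2 bromide F5. NaN(SiMe3)2 under high dilution closes the same C2–C3 bond to the 3-phenylsulfonyl cyclodecadiene F6, and PdCl2(dppp)/LiBHEt3 removes the sulfonyl group to give 25.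

Step 18. What may go wrong: poor facial selectivity at one or both olefins if the ring conformation opposes the catalyst, or over-oxidation of the methylene.

Step 17. What may go wrong: migration of the C1=C10 double bond or Z-to-E isomerisation through syn/anti equilibration of the π-allylpalladium intermediate. Fallback (sets out from 24, comes back at 25): the palladium pathway is abandoned for electron-transfer cleavage with Na(Hg), Na2HPO4, MeOH–THF at −20 °C, which goes through the allyl anion and is protonated at C2; no new compound is involved.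

Step 24. What may go wrong: slow olefination of the hindered ketone, which would allow epimerisation at C6 or C8, β-elimination that opens the 4,5-epoxide, or loss of silyloxide from the phosphonate carbanion. Fallback (sets out from 26, comes back at 35): the lactone is built by aldol addition. Lemieux–Johnson cleavage (OsO4 cat., NaIO4, 2,6-lutidine) of 26 gives the C7 ketone F7. The lithium enolate of methyl 3-(tert-butyldimethylsilyloxy)propanoate adds at −78 °C to give the tertiary aldol F8. DDQ removes the benzyl ether and the freed C6 hydroxyl lactonises to the β-hydroxy lactone F9. Dehydration with Martin sulfurane toward the acidic C11 hydrogen gives 35.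

Step 6. What may go wrong: loss of α-regioselectivity at the hindered secondary propargylic ether, giving the terminal stannane. Fallback (sets out from 9, comes back at 12): α-selective hydroalumination (NiCl2(dppp) cat., i-Bu2AlH), then MeLi and paraformaldehyde, gives the primary allylic alcohol F10, which MnO2 oxidises to 12.

Step 4. What may go wrong: insufficient or opposite enantioselection, or Z-to-E isomerisation of the enal during the slow addition. Fallback (sets out from 6, comes back at 7): LiC≡CSiMe3 adds to 6 at −78 °C to give the racemic alkynol F11. MnO2 gives the ynone F12. Midland reduction with (S)-Alpine-Borane, in which the alkynyl group is the small substituent, gives 7, which is desilylated to 8 as in step 4.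

## Further compounds

F1 | step 16 | (2Z,5R,7S,8Z)-5,10-bis(tert-butyldimethylsilyloxy)-7-(4-methoxybenzyloxy)-3,9-dimethyl-6-methylidenedeca-2,8-dien-1-yl acetate | CC(=O)OC/C=C(C)\C[C@@H](O[Si](C)(C)C(C)(C)C)C(=C)[C@@H](OCc1ccc(OC)cc1)/C=C(C)\CO[Si](C)(C)C(C)(C)C
F2 | step 16 | (2Z,5R,7S,8Z)-5-(tert-butyldimethylsilyloxy)-10-hydroxy-7-(4-methoxybenzyloxy)-3,9-dimethyl-6-methylidenedeca-2,8-dien-1-yl acetate | CC(=O)OC/C=C(C)\C[C@@H](O[Si](C)(C)C(C)(C)C)C(=C)[C@@H](OCc1ccc(OC)cc1)/C=C(C)\CO
F3 | step 16 | (2Z,5R,7S,8Z)-5-(tert-butyldimethylsilyloxy)-7-(4-methoxybenzyloxy)-3,9-dimethyl-6-methylidene-10-(phenylsulfonyl)deca-2,8-dien-1-yl acetate | CC(=O)OC/C=C(C)\C[C@@H](O[Si](C)(C)C(C)(C)C)C(=C)[C@@H](OCc1ccc(OC)cc1)/C=C(C)\CS(=O)(=O)c1ccccc1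
F4 | step 16 | (2Z,5R,7S,8Z)-5-(tert-butyldimethylsilyloxy)-7-(4-methoxybenzyloxy)-3,9-dimethyl-6-methylidene-10-(phenylsulfonyl)deca-2,8-dien-1-ol | OC/C=C(C)\C[C@@H](O[Si](C)(C)C(C)(C)C)C(=C)[C@@H](OCc1ccc(OC)cc1)/C=C(C)\CS(=O)(=O)c1ccccc1
F5 | step 16 | [(2Z,4S,6R,8Z)-10-bromo-6-(tert-butyldimethylsilyloxy)-4-(4-methoxybenzyloxy)-2,8-dimethyl-5-methylidenedeca-2,8-dien-1-yl] phenyl sulfone (C3 sulfone, C2 bromide) | BrC/C=C(C)\C[C@@H](O[Si](C)(C)C(C)(C)C)C(=C)[C@@H](OCc1ccc(OC)cc1)/C=C(C)\CS(=O)(=O)c1ccccc1
F6 | step 16 | (1(10)Z,4Z,6S,8R)-8-(tert-butyldimethylsilyloxy)-6-(4-methoxybenzyloxy)-4,10-dimethyl-7-methylidene-3-(phenylsulfonyl)cyclodeca-1(10),4-diene, both C3 epimers | CC(C)(C)[Si](C)(C)O[C@@H]1C/C(C)=C\CC(S(=O)(=O)c2ccccc2)/C(C)=C\[C@H](OCc2ccc(OC)cc2)C1=C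
F0 | step 17 | none | none
F7 | step 24 | (1R,4S,5R,6S,8R,10S)-8-(tert-butyldimethylsilyloxy)-1,10:4,5-diepoxy-6-(4-methoxybenzyloxy)-4,10-dimethylcyclodecan-7-one | CC(C)(C)[Si](C)(C)O[C@@H]1C[C@]2(C)O[C@@H]2CC[C@]2(C)O[C@@H]2[C@H](OCc2ccc(OC)cc2)C1=O
F8 | step 24 | methyl 3-(tert-butyldimethylsilyloxy)-2-[(1R,4S,5R,6S,8R,10S)-8-(tert-butyldimethylsilyloxy)-1,10:4,5-diepoxy-7-hydroxy-6-(4-methoxybenzyloxy)-4,10-dimethylcyclodecan-7-yl]propanoate (mixture at C7 and C11) | CC(C)(C)[Si](C)(C)O[C@@H]1C[C@]2(C)O[C@@H]2CC[C@]2(C)O[C@@H]2[C@H](OCc2ccc(OC)cc2)C1(O)C(CO[Si](C)(C)C(C)(C)C)C(=O)OC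
F9 | step 24 | (1R,4S,5R,6S,8R,10S)-8,13-bis(tert-butyldimethylsilyloxy)-1,10:4,5-diepoxy-7-hydroxygermacran-12,6-olide (mixture at C7 and C11) | CC(C)(C)[Si](C)(C)O[C@@H]1C[C@]2(C)O[C@@H]2CC[C@]2(C)O[C@@H]2[C@@H]2OC(=O)C(CO[Si](C)(C)C(C)(C)C)C21O
F10 | step 6 | (3S,4Z)-6-(tert-butyldimethylsilyloxy)-3-(4-methoxybenzyloxy)-5-methyl-2-methylidenehex-4-en-1-ol | OCC(=C)[C@@H](OCc1ccc(OC)cc1)/C=C(C)\CO[Si](C)(C)C(C)(C)C
F11 | step 4 | (Z)-6-(tert-butyldimethylsilyloxy)-5-methyl-1-(trimethylsilyl)hex-4-en-1-yn-3-ol (racemic) | C[Si](C)(C)C#CC(O)/C=C(C)\CO[Si](C)(C)C(C)(C)C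
F12 | step 4 | (Z)-6-(tert-butyldimethylsilyloxy)-5-methyl-1-(trimethylsilyl)hex-4-en-1-yn-3-one | C[Si](C)(C)C#CC(=O)/C=C(C)\CO[Si](C)(C)C(C)(C)C
A1 | alternative 1 | C5 iodo butenolide with free C4 hydroxyl, 1,10-epoxide and C8 silyl ether | CC(C)(C)[Si](C)(C)O[C@@H]1C[C@]2(C)O[C@@H]2CC[C@](C)(O)[C@@H](I)[C@@H]2OC(=O)C(COC(C)=O)=C21
A2 | alternative 1 | ten-membered (5Z,7(11)E)-dienoic acid with C4 hydroxyl, 1,10-epoxide, C8 silyl ether and C13 acetate | CC(C)(C)[Si](C)(C)O[C@@H]1C[C@]2(C)O[C@@H]2CC[C@](C)(O)/C=C\C1=C(\COC(C)=O)C(=O)O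
A3 | alternative 1 | (S)-linalool | C=C[C@@](C)(O)CCC=C(C)C
A4 | alternative 2 | (2Z,6Z)-3,7-dimethylcyclodeca-2,6-dien-1-one | C1CC/C(C)=C\CC/C(C)=C\C1=O
A5 | alternative 2 | (2Z,6Z)-1-ethenyl-3,7-dimethylcycloocta-2,6-dien-1-ol (racemic) | C=CC1(O)/C=C(C)\CC/C=C(C)\C1
A6 | alternative 3 | ten-membered C8 ketone with C10 tertiary hydroxyl, C1 p-methoxybenzyl ether, 4,5-epoxide and butenolide | O=C1C[C@](C)(O)[C@@H](OCc2ccc(OC)cc2)CC[C@]2(C)O[C@@H]2[C@@H]2OC(=O)C(COC(C)=O)=C21
A7 | alternative 3 | open-chain bromoacetyl butenolide with C10 methyl ketone, C1 p-methoxybenzyl ether and 4,5-epoxide | CC(=O)[C@@H](OCc1ccc(OC)cc1)CC[C@]1(C)O[C@@H]1[C@@H]1OC(=O)C(COC(C)=O)=C1C(=O)CBr
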